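Start from the easy case: where each step is first order, target per unit of charge does not depend on the charge, and the one step here that is not first order is the meeting of substrate with intermediate C.

    intermediate B → intermediate C (k1 = 0.0012 s⁻¹)
    intermediate C → decomposed reagent (k2 = 0.0012 s⁻¹)
    substrate + intermediate C → side product (k3 = 0.45 M⁻¹ s⁻¹)
    intermediate C → target (k4 = 0.0020 s⁻¹)
    intermediate A → intermediate B (k5 = 3.5 × 10⁻⁴ s⁻¹)
    substrate → intermediate A (k6 = 0.0021 s⁻¹)
    target ⇌ isomer of the product (K7 = 1.1, k7 = 0.0011 s⁻¹)

the same everywhere: time 6.0 min

| flask | substrate |
|---|---|
| south | 0.0030 M |
| north-east | 0.0060 M |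
| south-east | 0.012 M |
| west | 0.025 M |
| east | 0.050 M |

- [target] at the end for south, north-east, south-east, west, east, in this order
- the shape of the row from first to last (falls, then rises / rises all the way / hardly changes / rises, then falls / falls all the way)

- percent here means substrate units held: one side product counts as two
- "hardly changes" means that all values lie within two and a half points (for a concentration: within two and a half percent of the largest)
- run time (south): 6.0 min

I took a flask without that meeting as the zero of my scale, with target a fixed fraction Y of the charge c. Substrate reaches target through 4 first-order steps, so early on Y is the product of their constants and the run time to the power 4, divided by 4 factorial. The next term of the series in time trims this by each first-order loss met on the way, each with equal weight, over a clock τ equal to the run divided by 5, here 1.20 min. The losses of substrate, intermediate A, intermediate B, intermediate C and target sum to 0.00795 s⁻¹. Writing the trim as an exponential, I got Y = 0.0696%.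

The meeting is a pseudo-first-order loss of intermediate C, with constant 0.45 M⁻¹ s⁻¹ times the substrate present. I took that substrate at mid-run, a fraction s = 68.5% of the charge. I then reckoned in two ways the charge at which the meeting halves the target per charge. One way treats intermediate C as steady, so that the meeting matches its two first-order exits, together 0.00320 s⁻¹, at a charge of 0.0104 M. The other way keeps the youth of the run: as an approximation I counted 1/τ as a further exit rate of intermediate C beside its two first-order exits, so that target per charge is Y/(1 + c/c*), where c* is the sum of 1/τ and the exits, divided by the meeting constant times s. That gives 0.0554 M, the crossover charge c*.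

The two ways part by a factor of 5.33, and I found the steady one to be the cheat. It needs intermediate C to live far shorter than the run, yet the exits give it 5.21 min against 6.0 min. The clock rate 0.0139 s⁻¹ is larger than the exits, so in c* the youth of the run weighs more than they do. The east charge 0.050 M lies below c*, and c/(1 + c/c*) climbs with c. I therefore committed to a flattening rise, from 1.98 × 10⁻⁶ M in the south flask to 1.83 × 10⁻⁵ M in the east flask.

The forecast gave 2.000 × 10⁻⁶ M, 3.750 × 10⁻⁶ M, 6.800 × 10⁻⁶ M, 1.170 × 10⁻⁵ M and 1.750 × 10⁻⁵ M, shape rises all the way, holding that the stronger scavenging lowers the yield but “this does not offset the larger feed”. My east value stood above its last point.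

The flasks gave 2.01 × 10⁻⁶ M, 3.83 × 10⁻⁶ M, 6.96 × 10⁻⁶ M, 1.21 × 10⁻⁵ M and 1.82 × 10⁻⁵ M, shape rises all the way. At the end the east flask held 0.500% of its charge as side product and 0.0364% as target, while the south flask held 0.0547% and 0.0671%. The crossover charge then served the west flask, which I had not reckoned: its 0.025 M is 0.451 of c*, so Y/(1 + c/c*) times the charge gives 1.20 × 10⁻⁵ M, and the west flask held 1.21 × 10⁻⁵ M.

The constants are made up; the run is a simulation.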